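**Plan**

1. Cuts: the side chain at the CH2–CH= bond two carbons from the ring (B-alkyl Suzuki–Miyaura), the hydroxypropyl chain between its first and second carbon (Wittig on a lactol), then the cyclohexane at C3–C4 and C6–C1 together (ring locants: C1 carbinol carbon, C2 quaternary carbon, C3 the CH, C4 alkylidene carbon, C5 and C6 the CH2 groups).
2. Feature used: C4(=C(CH3)C)–C5–C6 is a ring-opened 2-cyclopropylidenepropyl unit, and C3 and C1 sit 1,3 on the quaternary C2. A C3 radical can add to the cyclopropane ring carbon (C4), the ring opens to a C6 radical, and its samarium form adds to the C1 ketone.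
3. Forward order: C2 by an enantioselective Ireland–Claisen rearrangement; the cyclopropylidene alcohol is tied on as an acetal (temporary tether); one SmI2 relay closes a dihydropyran (not in the target, opened later) and then the cyclohexane; side chain by Suzuki coupling; tether ring opened, chain completed, allylic alcohol oxidised.
4. Stereochemistry: C2 from the chiral boron reagent; C3 and C1 from C2 in the key step (both C3 epimers of the precursor converge through the planar radical); enal geometry from the tether ring; side-chain carbinol from a chiral phosphoric acid; E alkenes from syn-carboalumination.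

Key step: step 10

Remark: the enantiomer of the chiral boron reagent (step 6) that leads to acid 13 is assigned by a test run. The sense of induction of the chiral phosphoric acid (step 13) is assigned by analogy with the parent reaction; if a first run shows the opposite sense, the enantiomeric catalyst is taken.

**Route**

Step 1
Reactants: 1 [(1-ethoxycyclopropyl)oxy]trimethylsilane; 2 ethyl 2-(triphenyl-λ5-phosphanylidene)propanoate
Product: 4 ethyl 2-cyclopropylidenepropanoate, via cyclopropanone 3 (not isolated)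
Conditions: PhCO2H (10 mol%), toluene, 90 °C
Reagents that add atoms: none
Why: Acid-catalysed release of cyclopropanone from its silyl hemiketal and Wittig olefination with the stabilised ylide should give the cyclopropylidene ester, the strained ketone being reactive enough for a disubstituted ylide.

Step 2
Reactants: 4 ethyl 2-cyclopropylidenepropanoate
Product: 5 2-cyclopropylidenepropan-1-ol
Conditions: i-Bu2AlH (2.2 equiv), CH2Cl2, −78 → 0 °C; aq. Rochelle salt
Reagents that add atoms: none
Why: 1,2-Reduction of the conjugated ester by the aluminium hydride gives the allylic alcohol and leaves the tetrasubstituted alkene untouched.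

Step 3
Reactants: 6 methyl 3,3-dimethoxypropanoate
Product: 7 3,3-dimethoxypropanoic acid
Conditions: LiOH, THF/H2O, 0 °C → rt; then cold 1 M HCl to pH 4
Reagents that add atoms: lithium hydroxide [Li+].[OH-]
Why: Mild saponification followed by careful acidification keeps the dimethyl acetal.

Step 4
Reactants: 8 (2E)-3-methylpent-2-en-4-yn-1-ol
Product: 10 (2E)-3-methyl-5-(trimethylsilyl)pent-2-en-4-yn-1-ol, via bis-silyl ether 9 (not isolated)
Conditions: n-BuLi (2.2 equiv), THF, −78 °C; Me3SiCl (2.3 equiv), −78 °C → rt; then 1 M HCl, rt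
Reagents that add atoms: chlorotrimethylsilane C[Si](C)(C)Cl
Why: O,C-Bis-silylation of the dianion and selective hydrolysis of the labile O–Si bond leave the alkyne capped for the later palladium and samarium steps.

Step 5
Reactants: 10 (2E)-3-methyl-5-(trimethylsilyl)pent-2-en-4-yn-1-ol; 7 3,3-dimethoxypropanoic acid
Product: 11 (2E)-3-methyl-5-(trimethylsilyl)pent-2-en-4-yn-1-yl 3,3-dimethoxypropanoate
Conditions: DCC, DMAP (10 mol%), CH2Cl2, 0 °C → rt
Reagents that add atoms: none
Why: Steglich esterification under neutral conditions tolerates the acetal, the enyne and the silyl group.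

Step 6
Reactants: 11 (2E)-3-methyl-5-(trimethylsilyl)pent-2-en-4-yn-1-yl 3,3-dimethoxypropanoate
Product: 13 (3S)-2-(dimethoxymethyl)-3-methyl-3-[(trimethylsilyl)ethynyl]pent-4-enoic acid, via boron ketene acetal 12 (not isolated)
Conditions: trans-2-bromo-4,5-diphenyl-1,3-bis(4-methylphenylsulfonyl)-1,3,2-diazaborolidine (1.1 equiv, enantiomer chosen for the 3S configuration of 13), Et3N, toluene/hexane, −78 °C then −20 °C; aqueous work-up
Reagents that add atoms: none
Why: Enantioselective Ireland–Claisen rearrangement: the chiral boron ketene acetal rearranges through a chair transition state whose enolate face is fixed by the diazaborolidine, which sets the quaternary carbon (ring C2 of the target) as S; the carboxyl-bearing carbon may form as either epimer because it becomes a planar radical in step 10.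

Step 7
Reactants: 13 (3S)-2-(dimethoxymethyl)-3-methyl-3-[(trimethylsilyl)ethynyl]pent-4-enoic acid
Product: 14 (3S)-3-acetyl-2-(dimethoxymethyl)-3-methyl-5-(trimethylsilyl)pent-4-ynoic acid
Conditions: PdCl2 (10 mol%), Cu(OAc)2 (20 mol%), O2 (1 atm), DMA/H2O, rt
Reagents that add atoms: water O
Why: Tsuji–Wacker oxidation should convert the monosubstituted alkene into the methyl ketone with Markovnikov selectivity, the acetate buffer sparing the acetal and the silyl-capped alkyne staying inert.

Step 8
Reactants: 14 (3S)-3-acetyl-2-(dimethoxymethyl)-3-methyl-5-(trimethylsilyl)pent-4-ynoic acid; 5 2-cyclopropylidenepropan-1-ol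
Product: 15 (3S)-3-acetyl-2-{bis[(2-cyclopropylidenepropyl)oxy]methyl}-3-methyl-5-(trimethylsilyl)pent-4-ynoic acid
Conditions: 5 (3 equiv), PPTS (5 mol%), toluene, 5 Å MS, 45 °C
Reagents that add atoms: none
Why: Acid-catalysed transacetalisation driven by removal of methanol installs two identical cyclopropylidene arms, so the acetal carbon is not a stereocenter before the key step.

Step 9
Reactants: 15 (3S)-3-acetyl-2-{bis[(2-cyclopropylidenepropyl)oxy]methyl}-3-methyl-5-(trimethylsilyl)pent-4-ynoic acid
Product: 16 1,3-dioxoisoindolin-2-yl ester of acid 15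
Conditions: N-hydroxyphthalimide, DIC, DMAP (5 mol%), CH2Cl2, rt
Reagents that add atoms: N-hydroxyphthalimide ON1C(=O)c2ccccc2C1=O
Why: Carbodiimide coupling gives the N-(acyloxy)phthalimide, a redox-active ester that is reduced far more easily than the ketone.

Step 10
Reactants: 16 1,3-dioxoisoindolin-2-yl ester of acid 15
Product: 21 (7R,8S,8aS)-1-[(2-cyclopropylidenepropyl)oxy]-4,7,8-trimethyl-8-[(trimethylsilyl)ethynyl]-3,5,6,7,8,8a-hexahydro-1H-isochromen-7-ol, via secondary alkyl radical 17 (not isolated), via spirocyclic cyclopropylcarbinyl radical 18 (not isolated), via primary alkyl radical 19 (not isolated), via primary alkylsamarium diiodide 20 (not isolated)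
Conditions: SmI2 (3 equiv, 0.1 M in THF, added over 2 h), HMPA (12 equiv), THF, −20 °C → rt; sat. aq. NH4Cl
Reagents that add atoms: none
Why: Proposed new method: electron transfer from divalent samarium to the N-(acyloxy)phthalimide expels CO2 and leaves the secondary radical 17 at C3, which attacks the cyclopropane ring carbon of one of the two identical arms (C3–C4), the tertiary cyclopropylcarbinyl radical 18 opens at once to the primary radical 19 with the new tetrasubstituted C=C held inside the dihydropyran, and a second SmI2 turns 19 into the alkylsamarium 20, which adds to the methyl ketone (C6–C1). The closest known reaction types are the Ueno–Stork acetal-tethered radical cyclization, radical addition to alkylidenecyclopropanes with ring opening, reductive decarboxylative radical formation from N-hydroxyphthalimide esters and the SmI2 radical cyclization–Barbier sequence; their combination in one relay through a cyclopropane is the new element. The dihydropyran closes 6-endo-trig (the 5-exo mode would give a cyclopropyl σ-radical) and the cyclohexane closes by 6-exo addition to the carbonyl group. C3 is controlled by allylic strain about the C3–C2 bond (the slim alkynyl group eclipses the acetal carbon and the acetyl group shields the rear face, so that the C3 hydrogen ends trans to the C2 methyl group as in the target), C1 is controlled in the chair-like Barbier transition state with the bulky samarium-bound oxygen equatorial and the ketone methyl axial, anti to the axial C2 methyl group, and the acetal carbon forms as an anomeric mixture that is lost in step 20. The step needs reduction of the ester before the ketone (slow addition of SmI2), cyclization of 17 faster than its reduction or 1,2-acyl shift (the short acetal tether), ring opening of 18 before reduction (a tertiary, non-stabilised radical that SmI2 reduces slowly) and reduction of 19 before hydrogen abstraction (HMPA).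

Step 11
Reactants: 21 (7R,8S,8aS)-1-[(2-cyclopropylidenepropyl)oxy]-4,7,8-trimethyl-8-[(trimethylsilyl)ethynyl]-3,5,6,7,8,8a-hexahydro-1H-isochromen-7-ol
Product: 22 (7R,8S,8aS)-1-[(2-cyclopropylidenepropyl)oxy]-8-ethynyl-4,7,8-trimethyl-3,5,6,7,8,8a-hexahydro-1H-isochromen-7-ol
Conditions: K2CO3, MeOH, rt
Reagents that add atoms: none
Why: Base-mediated methanolysis of the alkynyl C–Si bond leaves the acetal, the tertiary alcohol and the alkenes untouched.

Step 12
Reactants: 22 (7R,8S,8aS)-1-[(2-cyclopropylidenepropyl)oxy]-8-ethynyl-4,7,8-trimethyl-3,5,6,7,8,8a-hexahydro-1H-isochromen-7-ol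
Product: 23 (7R,8R,8aS)-1-[(2-cyclopropylidenepropyl)oxy]-8-ethenyl-4,7,8-trimethyl-3,5,6,7,8,8a-hexahydro-1H-isochromen-7-ol
Conditions: H2 (1 atm), Pd/CaCO3 poisoned with Pb(OAc)2, quinoline, EtOAc, rt
Reagents that add atoms: none
Why: Lindlar semi-hydrogenation should stop at the monosubstituted alkene, and the two tetrasubstituted alkenes do not react on the poisoned catalyst.

Step 13
Reactants: 24 3-methylbut-2-enal; 25 4,4,5,5-tetramethyl-2-(propa-1,2-dien-1-yl)-1,3,2-dioxaborolane
Product: 26 (4R)-6-methylhept-5-en-1-yn-4-ol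
Conditions: (R)-3,3'-bis(2,4,6-triisopropylphenyl)-1,1'-binaphthyl-2,2'-diyl hydrogen phosphate (5 mol%), toluene, 4 Å MS, −20 °C; aqueous work-up
Reagents that add atoms: none
Why: Chiral phosphoric acid-catalysed asymmetric propargylation of the aldehyde by the allenylboronate through a closed six-membered transition state sets the R carbinol.

Step 14
Reactants: 26 (4R)-6-methylhept-5-en-1-yn-4-ol
Product: 27 tert-butyl{[(4R)-6-methylhept-5-en-1-yn-4-yl]oxy}dimethylsilane
Conditions: t-BuMe2SiCl, imidazole, DMF, rt
Reagents that add atoms: tert-butyl(chloro)dimethylsilane CC(C)(C)[Si](C)(C)Cl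
Why: Standard silylation protects the allylic alcohol for the organometallic steps.

Step 15
Reactants: 27 tert-butyl{[(4R)-6-methylhept-5-en-1-yn-4-yl]oxy}dimethylsilane
Product: 29 tert-butyl{[(4R,6E)-7-iodo-2,6-dimethylhepta-2,6-dien-4-yl]oxy}dimethylsilane, via alkenylalane 28 (not isolated)
Conditions: AlMe3 (2 equiv), Cp2ZrCl2 (0.2 equiv), CH2Cl2, 0 °C → rt; then I2, THF, −30 → 0 °C
Reagents that add atoms: trimethylalumane C[Al](C)C; iodine II
Why: Zirconium-catalysed syn-carboalumination (Negishi carboalumination) adds CH3 and aluminium across the terminal alkyne, and iodinolysis with retention gives the E alkenyl iodide.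

Step 16
Reactants: 29 tert-butyl{[(4R,6E)-7-iodo-2,6-dimethylhepta-2,6-dien-4-yl]oxy}dimethylsilane; 30 (4-iodobut-1-yn-1-yl)trimethylsilane
Product: 32 tert-butyl{[(4R,6E)-2,6-dimethyl-11-(trimethylsilyl)undeca-2,6-dien-10-yn-4-yl]oxy}dimethylsilane, via alkylzinc iodide 31 (not isolated)
Conditions: Zn dust, LiCl, THF, 40 °C (from 30); then 29, PdCl2(dppf) (5 mol%), THF, rt
Reagents that add atoms: none
Why: Negishi coupling of the alkylzinc iodide with the alkenyl iodide proceeds with retention of the E geometry.

Step 17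
Reactants: 32 tert-butyl{[(4R,6E)-2,6-dimethyl-11-(trimethylsilyl)undeca-2,6-dien-10-yn-4-yl]oxy}dimethylsilane
Product: 33 tert-butyl{[(4R,6E)-2,6-dimethylundeca-2,6-dien-10-yn-4-yl]oxy}dimethylsilane
Conditions: K2CO3, MeOH, rt
Reagents that add atoms: none
Why: Methanolysis removes the alkynyl silyl group and leaves the silyl ether.

Step 18
Reactants: 33 tert-butyl{[(4R,6E)-2,6-dimethylundeca-2,6-dien-10-yn-4-yl]oxy}dimethylsilane
Product: 35 tert-butyl{[(4R,6E,10E)-11-iodo-2,6,10-trimethylundeca-2,6,10-trien-4-yl]oxy}dimethylsilane, via alkenylalane 34 (not isolated)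
Conditions: AlMe3 (2 equiv), Cp2ZrCl2 (0.2 equiv), CH2Cl2, 0 °C → rt; then I2, THF, −30 → 0 °C
Reagents that add atoms: trimethylalumane C[Al](C)C; iodine II
Why: A second carboalumination–iodination builds the next E trisubstituted alkenyl iodide with the same syn selectivity.

Step 19
Reactants: 23 (7R,8R,8aS)-1-[(2-cyclopropylidenepropyl)oxy]-8-ethenyl-4,7,8-trimethyl-3,5,6,7,8,8a-hexahydro-1H-isochromen-7-ol; 35 tert-butyl{[(4R,6E,10E)-11-iodo-2,6,10-trimethylundeca-2,6,10-trien-4-yl]oxy}dimethylsilane
Product: 37 side-chain-coupled bicyclic acetal (stereocenters as in 21 and 35), via B-alkyl-9-BBN borane 36 (not isolated)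
Conditions: 9-BBN-H (2.5 equiv), THF, 0 °C → rt; then 35, PdCl2(dppf) (5 mol%), AsPh3, Cs2CO3, DMF/H2O, rt
Reagents that add atoms: none
Why: 9-BBN hydroborates only the monosubstituted vinyl group (anti-Markovnikov), and the B-alkyl borane undergoes Suzuki–Miyaura coupling with the alkenyl iodide with retention of geometry.

Step 20
Reactants: 37 side-chain-coupled bicyclic acetal
Product: 38 side-chain-coupled lactol (3,6-dihydro-2H-pyran-2-ol fused to the cyclohexanol)
Conditions: PPTS (20 mol%), acetone/H2O, 40 °C
Reagents that add atoms: water O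
Why: Mild acid-catalysed acetal hydrolysis releases the second tether alcohol and leaves the six-membered lactol, which stores the first chain carbon as an aldehyde and keeps the allylic oxygen.

Step 21
Reactants: 38 side-chain-coupled lactol
Product: 39 allylic triol with the (E)-3-hydroxyprop-1-enyl chain at C3
Conditions: (2-hydroxyethyl)triphenylphosphonium bromide (4 equiv), n-BuLi (8 equiv), THF, −78 → 0 °C; then 38, 0 °C → rt
Reagents that add atoms: (2-hydroxyethyl)triphenylphosphonium bromide OCC[P+](c1ccccc1)(c1ccccc1)c1ccccc1.[Br-]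
Why: Wittig olefination of the lactol through its hydroxy aldehyde form with the β-oxido ylide appends the last two carbons of the hydroxypropyl chain and frees the allylic alcohol; the geometry of the new alkene does not matter.

Step 22
Reactants: 39 allylic triol with the (E)-3-hydroxyprop-1-enyl chain at C3
Product: 40 triol with the saturated 3-hydroxypropyl chain
Conditions: 2-nitrobenzenesulfonohydrazide (5 equiv), Et3N, CH2Cl2, rt
Reagents that add atoms: none
Why: Diimide, formed in the flask, reduces the 1,2-disubstituted alkene much faster than the tri- and tetrasubstituted ones.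

Step 23
Reactants: 40 triol with the saturated 3-hydroxypropyl chain
Product: 41 silyl-protected target (enal)
Conditions: MnO2 (20 equiv), CH2Cl2, rt
Reagents that add atoms: none
Why: MnO2 oxidises only the allylic primary alcohol to the enal, and the alkene geometry fixed by the former tether ring is kept.

Step 24
Reactants: 41 silyl-protected target (enal)
Product: 42 CNP0270422.1 (target)
Conditions: HF·pyridine, pyridine, THF, 0 °C → rt
Reagents that add atoms: none
Why: Buffered fluoride cleaves the silyl ether and spares the enal, the tertiary alcohol and the alkenes.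

**Compound list**

1 | [(1-ethoxycyclopropyl)oxy]trimethylsilane | CCOC1(CC1)O[Si](C)(C)C | starting material
2 | ethyl 2-(triphenyl-λ5-phosphanylidene)propanoate | CCOC(=O)C(C)=P(c1ccccc1)(c1ccccc1)c1ccccc1 | starting material
3 | cyclopropanone | O=C1CC1 | intermediate (not isolated)
4 | ethyl 2-cyclopropylidenepropanoate | CCOC(=O)C(C)=C1CC1 | intermediate
5 | 2-cyclopropylidenepropan-1-ol | OCC(C)=C1CC1 | intermediate
6 | methyl 3,3-dimethoxypropanoate | COC(=O)CC(OC)OC | starting material
7 | 3,3-dimethoxypropanoic acid | OC(=O)CC(OC)OC | intermediate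
8 | (2E)-3-methylpent-2-en-4-yn-1-ol | OC/C=C(\C)C#C | starting material
9 | trimethyl{[(2E)-3-methyl-5-(trimethylsilyl)pent-2-en-4-yn-1-yl]oxy}silane | C[Si](C)(C)OC/C=C(\C)C#C[Si](C)(C)C | intermediate (not isolated)
10 | (2E)-3-methyl-5-(trimethylsilyl)pent-2-en-4-yn-1-ol | OC/C=C(\C)C#C[Si](C)(C)C | intermediate
11 | (2E)-3-methyl-5-(trimethylsilyl)pent-2-en-4-yn-1-yl 3,3-dimethoxypropanoate | COC(OC)CC(=O)OC/C=C(\C)C#C[Si](C)(C)C | intermediate
12 | boron ketene acetal of 11 carrying the trans-4,5-diphenyl-1,3-ditosyl-1,3,2-diazaborolidin-2-yl group on oxygen (diazaborolidine stereochemistry not shown) | COC(OC)C=C(OC/C=C(\C)C#C[Si](C)(C)C)OB1N(S(=O)(=O)c2ccc(C)cc2)C(c2ccccc2)C(c2ccccc2)N1S(=O)(=O)c1ccc(C)cc1 | intermediate (not isolated)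
13 | (3S)-2-(dimethoxymethyl)-3-methyl-3-[(trimethylsilyl)ethynyl]pent-4-enoic acid (either epimer at C2) | COC(OC)C(C(=O)O)[C@@](C)(C#C[Si](C)(C)C)C=C | intermediate
14 | (3S)-3-acetyl-2-(dimethoxymethyl)-3-methyl-5-(trimethylsilyl)pent-4-ynoic acid (either epimer at C2) | COC(OC)C(C(=O)O)[C@@](C)(C#C[Si](C)(C)C)C(C)=O | intermediate
15 | (3S)-3-acetyl-2-{bis[(2-cyclopropylidenepropyl)oxy]methyl}-3-methyl-5-(trimethylsilyl)pent-4-ynoic acid (either epimer at C2) | OC(=O)C(C(OCC(C)=C1CC1)OCC(C)=C1CC1)[C@@](C)(C#C[Si](C)(C)C)C(C)=O | intermediate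
16 | 1,3-dioxoisoindolin-2-yl ester of acid 15 | O=C(ON1C(=O)c2ccccc2C1=O)C(C(OCC(C)=C1CC1)OCC(C)=C1CC1)[C@@](C)(C#C[Si](C)(C)C)C(C)=O | intermediate
17 | secondary alkyl radical formed from 16 by loss of CO2 and phthalimide anion | [CH](C(OCC(C)=C1CC1)OCC(C)=C1CC1)[C@@](C)(C#C[Si](C)(C)C)C(C)=O | intermediate (not isolated)
18 | spirocyclic tertiary cyclopropylcarbinyl radical (tetrahydropyran spiro-fused to cyclopropane) | CC(=O)[C@](C)(C#C[Si](C)(C)C)[C@H]1C(OCC(C)=C2CC2)OC[C](C)C13CC3 | intermediate (not isolated)
19 | ring-opened primary alkyl radical (2-(dihydropyranyl)ethyl radical) | CC(=O)[C@](C)(C#C[Si](C)(C)C)[C@H]1C(OCC(C)=C2CC2)OCC(C)=C1C[CH2] | intermediate (not isolated)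
20 | primary alkylsamarium diiodide (trivalent samarium) | CC(=O)[C@](C)(C#C[Si](C)(C)C)[C@H]1C(OCC(C)=C2CC2)OCC(C)=C1CC[Sm](I)I | intermediate (not isolated)
21 | (7R,8S,8aS)-1-[(2-cyclopropylidenepropyl)oxy]-4,7,8-trimethyl-8-[(trimethylsilyl)ethynyl]-3,5,6,7,8,8a-hexahydro-1H-isochromen-7-ol (anomeric mixture at C1) | C[Si](C)(C)C#C[C@]1(C)[C@H]2C(OCC(C)=C3CC3)OCC(C)=C2CC[C@@]1(C)O | intermediate
22 | (7R,8S,8aS)-1-[(2-cyclopropylidenepropyl)oxy]-8-ethynyl-4,7,8-trimethyl-3,5,6,7,8,8a-hexahydro-1H-isochromen-7-ol (anomeric mixture) | C#C[C@]1(C)[C@H]2C(OCC(C)=C3CC3)OCC(C)=C2CC[C@@]1(C)O | intermediate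
23 | (7R,8R,8aS)-1-[(2-cyclopropylidenepropyl)oxy]-8-ethenyl-4,7,8-trimethyl-3,5,6,7,8,8a-hexahydro-1H-isochromen-7-ol (anomeric mixture) | C=C[C@]1(C)[C@H]2C(OCC(C)=C3CC3)OCC(C)=C2CC[C@@]1(C)O | intermediate
24 | 3-methylbut-2-enal | CC(C)=CC=O | starting material
25 | 4,4,5,5-tetramethyl-2-(propa-1,2-dien-1-yl)-1,3,2-dioxaborolane | C=C=CB1OC(C)(C)C(C)(C)O1 | starting material
26 | (4R)-6-methylhept-5-en-1-yn-4-ol | CC(C)=C[C@H](O)CC#C | intermediate
27 | tert-butyl{[(4R)-6-methylhept-5-en-1-yn-4-yl]oxy}dimethylsilane | CC(C)=C[C@H](O[Si](C)(C)C(C)(C)C)CC#C | intermediate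
28 | (E)-alkenyl(dimethyl)alane from 27 | CC(C)=C[C@H](O[Si](C)(C)C(C)(C)C)C/C(C)=C/[Al](C)C | intermediate (not isolated)
29 | tert-butyl{[(4R,6E)-7-iodo-2,6-dimethylhepta-2,6-dien-4-yl]oxy}dimethylsilane | CC(C)=C[C@H](O[Si](C)(C)C(C)(C)C)C/C(C)=C/I | intermediate
30 | (4-iodobut-1-yn-1-yl)trimethylsilane | C[Si](C)(C)C#CCCI | starting material
31 | [4-(trimethylsilyl)but-3-yn-1-yl]zinc iodide | C[Si](C)(C)C#CCC[Zn]I | intermediate (not isolated)
32 | tert-butyl{[(4R,6E)-2,6-dimethyl-11-(trimethylsilyl)undeca-2,6-dien-10-yn-4-yl]oxy}dimethylsilane | CC(C)=C[C@H](O[Si](C)(C)C(C)(C)C)C/C(C)=C/CCC#C[Si](C)(C)C | intermediate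
33 | tert-butyl{[(4R,6E)-2,6-dimethylundeca-2,6-dien-10-yn-4-yl]oxy}dimethylsilane | CC(C)=C[C@H](O[Si](C)(C)C(C)(C)C)C/C(C)=C/CCC#C | intermediate
34 | (E,E)-alkenyl(dimethyl)alane from 33 | CC(C)=C[C@H](O[Si](C)(C)C(C)(C)C)C/C(C)=C/CC/C(C)=C/[Al](C)C | intermediate (not isolated)
35 | tert-butyl{[(4R,6E,10E)-11-iodo-2,6,10-trimethylundeca-2,6,10-trien-4-yl]oxy}dimethylsilane | CC(C)=C[C@H](O[Si](C)(C)C(C)(C)C)C/C(C)=C/CC/C(C)=C/I | intermediate
36 | B-alkyl-9-borabicyclo[3.3.1]nonane from 23 (boron on the terminal carbon of the former vinyl group) | C1CC2CCCC(C1)B2CC[C@]1(C)[C@H]2C(OCC(C)=C3CC3)OCC(C)=C2CC[C@@]1(C)O | intermediate (not isolated)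
37 | side-chain-coupled bicyclic acetal: 21-type hexahydroisochromen-7-ol carrying at C8 the (3E,7E,10R)-10-[(tert-butyldimethylsilyl)oxy]-4,8,12-trimethyltrideca-3,7,11-trienyl chain | CC(C)=C[C@H](O[Si](C)(C)C(C)(C)C)C/C(C)=C/CC/C(C)=C/CC[C@]1(C)[C@H]2C(OCC(C)=C3CC3)OCC(C)=C2CC[C@@]1(C)O | intermediate
38 | side-chain-coupled lactol (1-hydroxy analogue of 37, anomeric mixture) | CC(C)=C[C@H](O[Si](C)(C)C(C)(C)C)C/C(C)=C/CC/C(C)=C/CC[C@]1(C)[C@H]2C(O)OCC(C)=C2CC[C@@]1(C)O | intermediate
39 | allylic triol: cyclohexanol with the (E)-3-hydroxyprop-1-enyl chain at C3 and the exocyclic 1-hydroxypropan-2-ylidene group at C4 (CH2OH cis to C3) | CC(C)=C[C@H](O[Si](C)(C)C(C)(C)C)C/C(C)=C/CC/C(C)=C/CC[C@]1(C)[C@@H](/C=C/CO)/C(=C(/C)CO)CC[C@@]1(C)O | intermediate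
40 | triol with the saturated 3-hydroxypropyl chain at C3 | CC(C)=C[C@H](O[Si](C)(C)C(C)(C)C)C/C(C)=C/CC/C(C)=C/CC[C@]1(C)[C@@H](CCCO)/C(=C(/C)CO)CC[C@@]1(C)O | intermediate
41 | tert-butyldimethylsilyl ether of the target at the side-chain carbinol | CC(C)=C[C@H](O[Si](C)(C)C(C)(C)C)C/C(C)=C/CC/C(C)=C/CC[C@]1(C)[C@@H](CCCO)/C(=C(/C)C=O)CC[C@@]1(C)O | intermediate
42 | CNP0270422.1 | CC(C)=C[C@H](O)C/C(C)=C/CC/C(C)=C/CC[C@]1(C)[C@@H](CCCO)/C(=C(/C)C=O)CC[C@@]1(C)O | target

**Step count and risks**

Total step count: 24 (steps 1–2 tether alcohol, step 3 acid, steps 4–12 ring fragment, steps 13–18 side chain, steps 19–24 union and endgame). Longest linear sequence: 15 steps (steps 4–12 and 19–24, from 8 to 42).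

Steps most likely to fail:

1. Step 10 (Proposed new method). The first radical may be reduced or undergo a 1,2-acyl shift before it cyclizes, the primary radical may abstract hydrogen before it is reduced, and the facial selectivity at C3 may be poor. Fallback (known reactions, stepwise instead of one relay): it sets out from 15 and returns at 21. Barton iododecarboxylation of 15 (N-hydroxypyridine-2-thione, DCC; then hν, CHI3) gives the secondary iodide F1. Iodine-atom-transfer radical cyclization (Et3B, air, benzene) closes the dihydropyran with ring opening of the cyclopropane and delivers the primary iodide F2, at which stage C3 diastereomers can be separated. A separate SmI2–HMPA Barbier cyclization of F2 then gives 21.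

2. Step 6. The Lewis-acidic bromoborane may cleave the dimethyl acetal, and the enantioselectivity may erode. Fallback (chirality transfer from a carbinol instead of reagent control): it sets out from 10 and returns at 14. MnO2 oxidation of 10 gives the enynal F3. Addition of Me2Zn in the presence of a chiral amino alcohol ((+)-3-exo-morpholinoisoborneol) gives the secondary alcohol F4. Steglich esterification with 7 gives the ester F5. Ireland–Claisen rearrangement (LDA, Me3SiCl, THF, −78 °C → rt) through the chair with the carbinol methyl group equatorial gives the (E)-propenyl acid F6 with the same quaternary configuration as 13. Ozonolysis (O3, then Me2S) gives the aldehyde acid F7, and MeMgBr gives the secondary alcohol, which should close to the γ-lactone F8. Saponification (LiOH) and oxidation of the hydroxy carboxylate (TEMPO, NaOCl, buffered) give 14.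

3. Step 22. The trisubstituted alkenes may be over-reduced, or the reduction may stay incomplete. Fallback (conjugated ester and hydride conjugate reduction instead of diimide): it sets out from 38 and returns at 40. Wittig olefination of 38 with Ph3P=CHCO2Et gives the (E)-enoate F9. Conjugate reduction with [(Ph3P)CuH]6 touches only the enoate and gives the saturated ester F10. Reduction with i-Bu2AlH gives 40.

Further compounds
F1 | step 10 | 3-[2,2-bis(2-cyclopropylidenepropoxy)-1-iodoethyl]-3-methyl-5-(trimethylsilyl)pent-4-yn-2-one (quaternary carbon as in 15, either epimer at the CHI carbon) | CC(=O)[C@](C)(C#C[Si](C)(C)C)C(I)C(OCC(C)=C1CC1)OCC(C)=C1CC1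
F2 | step 10 | 3-[2-(2-cyclopropylidenepropoxy)-4-(2-iodoethyl)-5-methyl-3,6-dihydro-2H-pyran-3-yl]-3-methyl-5-(trimethylsilyl)pent-4-yn-2-one (configured as in 19) | CC(=O)[C@](C)(C#C[Si](C)(C)C)[C@H]1C(OCC(C)=C2CC2)OCC(C)=C1CCI
F3 | step 6 | (2E)-3-methyl-5-(trimethylsilyl)pent-2-en-4-ynal | O=C/C=C(\C)C#C[Si](C)(C)C
F4 | step 6 | (2R,3E)-4-methyl-6-(trimethylsilyl)hex-3-en-5-yn-2-ol | C[C@@H](O)/C=C(\C)C#C[Si](C)(C)C
F5 | step 6 | (2R,3E)-4-methyl-6-(trimethylsilyl)hex-3-en-5-yn-2-yl 3,3-dimethoxypropanoate | COC(OC)CC(=O)O[C@H](C)/C=C(\C)C#C[Si](C)(C)C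
F6 | step 6 | (3S,4E)-2-(dimethoxymethyl)-3-methyl-3-[(trimethylsilyl)ethynyl]hex-4-enoic acid (either epimer at C2) | COC(OC)C(C(=O)O)[C@@](C)(C#C[Si](C)(C)C)/C=C/C
F7 | step 6 | 2-(dimethoxymethyl)-3-formyl-3-methyl-5-(trimethylsilyl)pent-4-ynoic acid (quaternary carbon as in F6) | COC(OC)C(C(=O)O)[C@@](C)(C#C[Si](C)(C)C)C=O
F8 | step 6 | 3-(dimethoxymethyl)-4,5-dimethyl-4-[(trimethylsilyl)ethynyl]oxolan-2-one (quaternary carbon as in F6) | COC(OC)C1C(=O)OC(C)[C@]1(C)C#C[Si](C)(C)C
F9 | step 22 | ethyl (E)-enoate analogue of 39 (CH=CH–CO2Et in place of CH=CH–CH2OH) | CC(C)=C[C@H](O[Si](C)(C)C(C)(C)C)C/C(C)=C/CC/C(C)=C/CC[C@]1(C)[C@@H](/C=C/C(=O)OCC)/C(=C(/C)CO)CC[C@@]1(C)O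
F10 | step 22 | saturated ethyl ester analogue of 40 (CH2CH2CO2Et in place of CH2CH2CH2OH) | CC(C)=C[C@H](O[Si](C)(C)C(C)(C)C)C/C(C)=C/CC/C(C)=C/CC[C@]1(C)[C@@H](CCC(=O)OCC)/C(=C(/C)CO)CC[C@@]1(C)O
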